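At the last reading of the elm run, 15.0 h, the substrate reads 0 %, so the leftover to follow is 30.3 % of target, crystals counted, and the late ratio asked for depends on how fast that leftover goes. Elm is the very flask asked about.

| setting | elm | flask |
|---|---|---|
| substrate | 0.20 M | 0.20 M |
| capture agent | 0.20 M | 0.200 M |
| remark | the very flask that is asked about, followed so far |  |
| time |  | 30 h |

elm run (percent of the substrate charged)

| time / h | target / % | isomer of the product / % | substrate / % |
|---|---|---|---|
| 0.833 | 4.8 | 3.9 | 72.4 |
| 2.50 | 21.2 | 17.0 | 38.1 |
| 4.00 | 30.8 | 27.3 | 21.0 |
| 6.00 | 35.4 | 33.2 | 10.0 |
| 10.0 | 36.6 | 41.0 | 2.5 |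
| 12.0 | 35.1 | 43.7 | 1.0 |
| 15.0 | 30.3 | 46.3 | 0 |

(standard deviation of a reading: 0.5 percentage points)

- amounts and yields of target count crystals too
- given per volume of solution although it is solid: crystals
- the analysis behind the earlier runs scatters by 0.5 percentage points, standard deviation
- steps under discussion: substrate -> open intermediate; open intermediate <-> target; open intermediate <-> isomer of the product; open intermediate + capture agent -> trapped intermediate; crystals <-> target

* ratio of target to isomer of the product at 15 min
* ratio of target to isomer of the product at 3.0 h
* ratio of target to isomer of the product at 30 h
* which of target and isomer of the product there is more of at 30 h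

We assume that while crystals last, dissolved target stays at saturation, so the loss in c(target) runs at a steady, zero-order pace. The last pair of readings gives 3.20 mM h⁻¹. But the scatter of two readings so close together is 0.471 mM h⁻¹, and carried forward that is too much. From 10.0 h to 15.0 h, the longer span gives 2.52 mM h⁻¹. The objection is that 2.5 % of substrate was still feeding target in that span. We compute just this correction, giving the feed target's share of what had reacted at 10.0 h, and estimate the drain, the steady loss of c(target) while crystals stand, at 2.90 mM h⁻¹.

Does the solid last? At this drain the target, crystals counted, empties at 35.9 h, later than the asked time. The objection is that the solid goes before the dissolved part does, and the readings do not give that part, so carrying the steady pace to 30 h remains an estimate. That leaves c(target) at 17.2 mM. The last pair of readings shows a gain in the isomer of the product of 0.542 for each unit of target lost, so we estimate that c(isomer of the product) reaches 116 mM, and our ratio at 30 h is 0.148. Target leads in the first readings, and in our estimate the isomer of the product is ahead at 30 h, the pattern of kinetic against thermodynamic control.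

The forecast gives 1.28 at 15 min, 1.2 at 3.0 h and 0.28 at 30 h, the last higher than ours, with isomer of the product ahead, on the ground that “The isomer is far more robust”.

The flask gives 1.59 at 15 min, 1.18 at 3.0 h and 0.244 at 30 h, with isomer of the product ahead.

    substrate → open intermediate (k = 0.390 h⁻¹)
    open intermediate ⇌ target (K = 0.870, k = 0.790 h⁻¹)
    open intermediate ⇌ isomer of the product (K = 36.0, k = 0.460 h⁻¹)
    open intermediate + capture agent → trapped intermediate (k = 0.960 M⁻¹ h⁻¹)
    crystals ⇌ target, rate k5*(cs5 - [target]) while solid is left; crystals form when [target] > cs5 (solubility = 8.20 mM, k = 7.70 h⁻¹)

At 30.0 h the flask still holds 9.90 % of crystals. We put the drain to use on the neighbour flask charged with 0.12 M of substrate. If it held the elm share at 15.0 h, its c(target) of 36.4 mM would empty at 27.6 h, earlier than 30 h. That neighbour flask shows crystals at 0 % and target at 1.44 % at 30.0 h.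

(The earlier runs and the new flask were computed for an exercise, noise included.)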